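The butanolide is disconnected at the O1–C5 bond, a β-acyloxy ketone linkage: C5 is β and C4 is α to the exocyclic aryl ketone carbonyl. The key-step precursor is therefore an open-chain γ-keto acid that already carries C3 (set by auxiliary-controlled enolate alkylation) but lacks C5. In one operation a Mannich reagent installs C5 on the only enolisable ketone α-carbon, loss of amine unveils an α-methylene ketone, and the C2 carboxylate adds to its CH2 terminus to close the lactone ring. Because C4 is α to the ketone it epimerises, so both C4 epimers converge on the trans (3R,4R) lactone. Hydrogenolysis of two benzyl ethers then gives the target.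

Key step: step 4

Assumption: the O-benzyl-protected propanoic acid and α-bromoketone used as starting materials are taken as purchasable compounds.

Step 1
Reactants: 1 3-[4-(benzyloxy)-3-methoxyphenyl]propanoic acid; 2 (S)-4-benzyloxazolidin-2-one
Product: 4 (S)-4-benzyl-3-{3-[4-(benzyloxy)-3-methoxyphenyl]propanoyl}oxazolidin-2-one, via mixed pivalic anhydride 3 (not isolated)
Conditions: PivCl, Et3N, THF, −20 °C; then LiCl, 2, −20 °C to rt
Reagents that add atoms: none
Why: Mixed-anhydride N-acylation of the oxazolidinone (LiCl/Et3N protocol) is a standard way to attach the Evans auxiliary, and no stereocentre is formed.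

Step 2
Reactants: 4 (S)-4-benzyl-3-{3-[4-(benzyloxy)-3-methoxyphenyl]propanoyl}oxazolidin-2-one; 5 2-bromo-1-[4-(benzyloxy)-3-methoxyphenyl]ethan-1-one
Product: 7 (S)-4-benzyl-3-{(R)-2-[4-(benzyloxy)-3-methoxybenzyl]-4-[4-(benzyloxy)-3-methoxyphenyl]-4-oxobutanoyl}oxazolidin-2-one, via sodium Z-enolate 6 (not isolated)
Conditions: NaN(SiMe3)2, THF, −78 °C; then 5 in THF, −78 to −30 °C; aq. NH4Cl
Reagents that add atoms: none
Why: In this Evans asymmetric alkylation the chelated sodium Z-enolate 6 should be alkylated by the highly SN2-reactive α-bromoketone on the face opposite the C4 benzyl group of the auxiliary, which sets the (R) centre that becomes C3 of the lactone.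

Step 3
Reactants: 7 (S)-4-benzyl-3-{(R)-2-[4-(benzyloxy)-3-methoxybenzyl]-4-[4-(benzyloxy)-3-methoxyphenyl]-4-oxobutanoyl}oxazolidin-2-one
Product: 9 (R)-2-[4-(benzyloxy)-3-methoxybenzyl]-4-[4-(benzyloxy)-3-methoxyphenyl]-4-oxobutanoic acid, via peroxy acid 8 (not isolated)
Conditions: LiOH, H2O2, THF/H2O, 0 °C; then aq. Na2SO3; then HCl to pH 2
Reagents that add atoms: hydrogen peroxide, OO
Why: Hydroperoxide cleavage of the N-acyloxazolidinone (LiOOH) attacks the exocyclic carbonyl selectively without epimerising the α-centre, the peroxy acid 8 is reduced by sulfite, and the benzyl-protected aryl ketone should be inert to alkaline peroxide at 0 °C.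

Step 4
Reactants: 9 (R)-2-[4-(benzyloxy)-3-methoxybenzyl]-4-[4-(benzyloxy)-3-methoxyphenyl]-4-oxobutanoic acid
Product: 13 (3R,4R)-4-[4-(benzyloxy)-3-methoxybenzoyl]-3-[4-(benzyloxy)-3-methoxybenzyl]dihydrofuran-2(3H)-one, via Mannich base 10 (not isolated), via α-methylene keto acid 11 (not isolated), via cis-lactone 12 (not isolated)
Conditions: CH2=NMe2+ I− (1.1 equiv), MeCN, 60 °C; then iPr2NEt (1.2 equiv), 60 °C, N2 sweep; wash (aq. NaHCO3); then DBU (0.1 equiv), CH2Cl2, 25 °C
Reagents that add atoms: N,N-dimethylmethyleneiminium iodide (Eschenmoser's salt), C=[N+](C)C.[I-]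
Why: The iminium salt aminomethylates the only enolisable position of 9, the CH2 between the stereocentre and the aryl ketone (the future C4), to give Mannich base 10 as its hydroiodide; on neutralisation 10 loses dimethylamine by retro-Michael (E1cB) elimination to the α-methylene ketone 11, and the C2 carboxylate adds to its CH2 terminus (oxa-Michael), forming the O1–C5 bond and the lactone ring. The closest known reaction types are the Mannich α-methylenation of aryl ketones with Eschenmoser's salt, the amine-exchange alkylation of carboxylates by ketonic Mannich bases and the classical formaldehyde route from 3-aroylpropanoic acids to 4-aroylbutanolides. The five-membered ring closes in a formally 5-endo-trig conjugate addition, which is reversible and is pulled forward by the stability of the γ-lactone and by removal of volatile dimethylamine; reversible re-addition of dimethylamine or iodide to 11 offers the same bond through a 5-exo-tet displacement. C4 arises by protonation of the aryl ketone enol and is not set kinetically: it is α to the ketone, so with DBU the cis-lactone 12 and the trans-lactone 13 equilibrate through the enolate and through reversible ring opening to 11, and the trans isomer with the aroyl group anti to the C3 benzyl group should be favoured thermodynamically. C3 is carried unchanged from 9, because its hydrogen is cross-conjugated with the enone in 11 and α only to a carboxylate or lactone carbonyl, far less acidic than the C4 hydrogen. The step needs site selectivity in the aminomethylation, secured by the single enolisable ketone α-carbon, and oxygen attack at CH2 in preference to intermolecular pathways, secured by the intramolecular five-ring geometry and by keeping free dimethylamine low.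

Step 5
Reactants: 13 (3R,4R)-4-[4-(benzyloxy)-3-methoxybenzoyl]-3-[4-(benzyloxy)-3-methoxybenzyl]dihydrofuran-2(3H)-one
Product: 14 (3R,4R)-4-(4-hydroxy-3-methoxybenzoyl)-3-(4-hydroxy-3-methoxybenzyl)dihydrofuran-2(3H)-one
Conditions: H2 (1 atm), 10% Pd/C, EtOAc, rt, stopped at complete debenzylation
Reagents that add atoms: none
Why: Hydrogenolysis of aryl benzyl ethers over Pd/C should be faster than reduction of the electron-rich aryl ketone and runs under neutral conditions, so the lactone and both stereocentres are retained.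

Compound list
1 | 3-[4-(benzyloxy)-3-methoxyphenyl]propanoic acid | COc1cc(CCC(=O)O)ccc1OCc1ccccc1 | starting material
2 | (S)-4-benzyloxazolidin-2-one | O=C1N[C@@H](Cc2ccccc2)CO1 | starting material
3 | 3-[4-(benzyloxy)-3-methoxyphenyl]propanoic pivalic anhydride | COc1cc(CCC(=O)OC(=O)C(C)(C)C)ccc1OCc1ccccc1 | intermediate
4 | (S)-4-benzyl-3-{3-[4-(benzyloxy)-3-methoxyphenyl]propanoyl}oxazolidin-2-one | COc1cc(CCC(=O)N2C(=O)OC[C@@H]2Cc2ccccc2)ccc1OCc1ccccc1 | intermediate
5 | 2-bromo-1-[4-(benzyloxy)-3-methoxyphenyl]ethan-1-one | COc1cc(C(=O)CBr)ccc1OCc1ccccc1 | starting material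
6 | sodium (Z)-enolate of 4 | COc1cc(C/C=C(\[O-])N2C(=O)OC[C@@H]2Cc2ccccc2)ccc1OCc1ccccc1.[Na+] | intermediate
7 | (S)-4-benzyl-3-{(R)-2-[4-(benzyloxy)-3-methoxybenzyl]-4-[4-(benzyloxy)-3-methoxyphenyl]-4-oxobutanoyl}oxazolidin-2-one | COc1cc(C[C@H](CC(=O)c2ccc(OCc3ccccc3)c(OC)c2)C(=O)N2C(=O)OC[C@@H]2Cc2ccccc2)ccc1OCc1ccccc1 | intermediate
8 | (R)-2-[4-(benzyloxy)-3-methoxybenzyl]-4-[4-(benzyloxy)-3-methoxyphenyl]-4-oxobutaneperoxoic acid | COc1cc(C[C@H](CC(=O)c2ccc(OCc3ccccc3)c(OC)c2)C(=O)OO)ccc1OCc1ccccc1 | intermediate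
9 | (R)-2-[4-(benzyloxy)-3-methoxybenzyl]-4-[4-(benzyloxy)-3-methoxyphenyl]-4-oxobutanoic acid | COc1cc(C[C@H](CC(=O)c2ccc(OCc3ccccc3)c(OC)c2)C(=O)O)ccc1OCc1ccccc1 | intermediate
10 | (2R)-2-[4-(benzyloxy)-3-methoxybenzyl]-3-[4-(benzyloxy)-3-methoxybenzoyl]-4-(dimethylamino)butanoic acid (both C3 epimers, formed as the hydroiodide) | COc1cc(C[C@H](C(CN(C)C)C(=O)c2ccc(OCc3ccccc3)c(OC)c2)C(=O)O)ccc1OCc1ccccc1 | intermediate
11 | (R)-2-[4-(benzyloxy)-3-methoxybenzyl]-3-[4-(benzyloxy)-3-methoxybenzoyl]but-3-enoic acid | COc1cc(C[C@H](C(=C)C(=O)c2ccc(OCc3ccccc3)c(OC)c2)C(=O)O)ccc1OCc1ccccc1 | intermediate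
12 | (3R,4S)-4-[4-(benzyloxy)-3-methoxybenzoyl]-3-[4-(benzyloxy)-3-methoxybenzyl]dihydrofuran-2(3H)-one (cis-lactone) | COc1cc(C[C@H]2C(=O)OC[C@H]2C(=O)c2ccc(OCc3ccccc3)c(OC)c2)ccc1OCc1ccccc1 | intermediate
13 | (3R,4R)-4-[4-(benzyloxy)-3-methoxybenzoyl]-3-[4-(benzyloxy)-3-methoxybenzyl]dihydrofuran-2(3H)-one (trans-lactone) | COc1cc(C[C@H]2C(=O)OC[C@@H]2C(=O)c2ccc(OCc3ccccc3)c(OC)c2)ccc1OCc1ccccc1 | intermediate
14 | (3R,4R)-4-(4-hydroxy-3-methoxybenzoyl)-3-(4-hydroxy-3-methoxybenzyl)dihydrofuran-2(3H)-one | COc1cc(C[C@H]2C(=O)OC[C@@H]2C(=O)c2ccc(O)c(OC)c2)ccc1O | target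

Total step count: 5
Longest linear sequence: 5 steps (1 to 14)

Steps most likely to fail

Step 4. The carboxylate conjugate addition may be slower than oligomerisation of the α-methylene ketone or than re-addition of dimethylamine, and released amine may open the lactone by aminolysis. The fallback sets out from 9 and uses the classical aldol route. Aqueous formaldehyde with K2CO3 in THF/H2O at 0 to 25 °C should hydroxymethylate the ketone α-carbon to give the aldol adduct (2R)-2-[4-(benzyloxy)-3-methoxybenzyl]-3-[4-(benzyloxy)-3-methoxybenzoyl]-4-hydroxybutanoic acid F1 as its carboxylate. Acidification with HCl should close the γ-lactone, here through the acyl–oxygen bond, and catalytic DBU in CH2Cl2 should equilibrate C4 to the trans isomer. The fallback comes back to the route at 13.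

Step 2. Proton transfer from the acidic α-bromoketone to the enolate, or addition of the enolate to the ketone carbonyl, may outrun C-alkylation. The fallback sets out from 4 and builds the aryl ketone after the alkylation. The same sodium enolate 6 is alkylated with tert-butyl bromoacetate (THF, −78 °C) to give tert-butyl (R)-3-[4-(benzyloxy)-3-methoxybenzyl]-4-[(S)-4-benzyl-2-oxooxazolidin-3-yl]-4-oxobutanoate F2, with the same facial sense. TFA with Et3SiH in CH2Cl2 at 0 °C should cleave the ester to (R)-3-[4-(benzyloxy)-3-methoxybenzyl]-4-[(S)-4-benzyl-2-oxooxazolidin-3-yl]-4-oxobutanoic acid F3. Thiophenol, EDC and DMAP in CH2Cl2 should convert it into S-phenyl (R)-3-[4-(benzyloxy)-3-methoxybenzyl]-4-[(S)-4-benzyl-2-oxooxazolidin-3-yl]-4-oxobutanethioate F4. Liebeskind–Srogl coupling of F4 with [4-(benzyloxy)-3-methoxyphenyl]boronic acid (Pd2(dba)3, tri(2-furyl)phosphine, copper thiophene-2-carboxylate CuO2CC4H3S with monovalent copper, THF, 50 °C) runs under neutral conditions and comes back to the route at 7.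

Step 5. Over-reduction of the benzylic ketone, to the carbinol and on to the methylene group, may accompany debenzylation. The fallback sets out from 13 and replaces hydrogenolysis by Lewis-acid ether cleavage: BCl3 with pentamethylbenzene as cation scavenger in CH2Cl2 at −78 °C should remove both benzyl groups without touching the ketone, the lactone or the methyl ethers. It arrives directly at 14 and makes no new compound.

Further compounds
F1 | step 4 | (2R)-2-[4-(benzyloxy)-3-methoxybenzyl]-3-[4-(benzyloxy)-3-methoxybenzoyl]-4-hydroxybutanoic acid (both C3 epimers) | COc1cc(C[C@H](C(CO)C(=O)c2ccc(OCc3ccccc3)c(OC)c2)C(=O)O)ccc1OCc1ccccc1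
F2 | step 2 | tert-butyl (R)-3-[4-(benzyloxy)-3-methoxybenzyl]-4-[(S)-4-benzyl-2-oxooxazolidin-3-yl]-4-oxobutanoate | COc1cc(C[C@H](CC(=O)OC(C)(C)C)C(=O)N2C(=O)OC[C@@H]2Cc2ccccc2)ccc1OCc1ccccc1
F3 | step 2 | (R)-3-[4-(benzyloxy)-3-methoxybenzyl]-4-[(S)-4-benzyl-2-oxooxazolidin-3-yl]-4-oxobutanoic acid | COc1cc(C[C@H](CC(=O)O)C(=O)N2C(=O)OC[C@@H]2Cc2ccccc2)ccc1OCc1ccccc1
F4 | step 2 | S-phenyl (R)-3-[4-(benzyloxy)-3-methoxybenzyl]-4-[(S)-4-benzyl-2-oxooxazolidin-3-yl]-4-oxobutanethioate | COc1cc(C[C@H](CC(=O)Sc2ccccc2)C(=O)N2C(=O)OC[C@@H]2Cc2ccccc2)ccc1OCc1ccccc1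
F0 | step 5 | none | none
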